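- A species cannot outrank E while E holds over half of the charge, and E cannot lead once it holds under a quarter, if Z, D, G and E share the whole charge.

| flask | E | Q | remark | time |
|---|---|---|---|---|
| Thursday's | 0.40 M | 200 mM (held) | run made earlier |  |
| Wednesday's | 0.60 M | 200 mM (held) | run made earlier |  |
| dusk | 0.80 M | 200 mM (held) |  | 15 min |
| midnight | 0.80 M | 200 mM (held) |  | 45 min |
| spring | 0.80 M | 200 mM (held) |  | 140 min |

| run | time / min | G / % | D / % | Z / % | E / % |
|---|---|---|---|---|---|
| Thursday's | 2.50 | 0.9 | 1.0 | 4.1 | 94.4 |
| Thursday's | 5.00 | 1.9 | 1.7 | 9.5 | 88.1 |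
| Thursday's | 8.00 | 0.4 | 4.9 | 16.8 | 77.2 |
| Thursday's | 10.0 | 2.5 | 7.6 | 19.3 | 70.2 |
| Thursday's | 12.0 | 3.9 | 8.9 | 21.2 | 66.6 |
| Thursday's | 15.0 | 4.1 | 12.2 | 20.5 | 62.8 |
| Wednesday's | 2.50 | 0 | 0 | 5.2 | 94.2 |
| Wednesday's | 5.00 | 0 | 0.1 | 10.7 | 88.7 |
| Wednesday's | 8.00 | 0 | 5.4 | 15.6 | 77.6 |
| Wednesday's | 10.0 | 0.8 | 5.9 | 17.5 | 73.2 |
| Wednesday's | 12.0 | 0.5 | 8.3 | 19.0 | 67.7 |
| Wednesday's | 15.0 | 4.5 | 12.1 | 20.2 | 62.5 |

(standard deviation of a reading: 1 percentage point)

1. which of these there is most of at the end, counted by the E in it, dusk (Z / D / E / G)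
2. which of these there is most of at the end, counted by the E in it, midnight (Z / D / E / G)
3. which of these there is most of at the end, counted by the E in it, spring (Z / D / E / G)
4. final amount of the leader among these, as a percentage of the E charged, in dusk
5. final amount of the leader among these, as a percentage of the E charged, in midnight
6. final amount of the leader among these, as a percentage of the E charged, in spring

- So I asked what the opposite outcome would require of the readings. With Q held, the percentages at 15.0 min barely moved between cE 0.40 M (62.8%) and cE 0.60 M (62.5%), and I carried them over to cE 0.80 M.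
- I took the pseudo-first-order constant of E from those readings, 0.0312 min⁻¹. This gave the half-life of E 22.2 min, the time for E to fall to half its amount, as a reading with its scatter.
- For E to lose dusk, its half-life would have had to lie under 15 min. It lay above that, so I committed to E at about 62.6%.
- For E to hold midnight, its half-life would have had to exceed 22.5 min. The reading fell short by 0.265 min, which is too close for the bound to exclude E, and I reckoned E at 24.6%.
- The bound did not choose among E, Z, D and G at midnight, and the spread of Z, D and G in Thursday's run at 15.0 min could not show their order at 45 min. I named G at midnight as a judgement from the chain Z, D, G, not as a result of the bound.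
- Spring lasted 6.30 half-lives, leaving E at about 1.27%, and I named G, the end of the chain.
- The forecast, holding that “each step looks first order in substrate”, gave E at 63% (59% to 66%) for dusk, G at 41% (31% to 51%) for midnight and G at 96% (86% to 99.5%) for spring.
- The flasks gave E at 63.7% in dusk, G at 39.6% in midnight and G at 93.6% in spring.

    E + L → Z (k = 0.213 L mol⁻¹ min⁻¹)
    L + Z → D (k = 0.529 L mol⁻¹ min⁻¹)
    L + D → G (k = 0.422 L mol⁻¹ min⁻¹)
    Q ⇌ L, rate k4*(csat - [L]) (kL = 0.674 min⁻¹)
    Z → J (k = 0.00412 min⁻¹)

- In spring, the E left moved by 6 points when the charge of E was raised to 4.06 M. In midnight, E stood at 24.1%, under a quarter, against my 24.6%. The flask like dusk but read at 1.0 h had run 2.70 half-lives, so the half-life gave E 15.4%; it held 14.2%, and G led at 58.2%.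

The numbers in the tables are calculated for an exercise, and the scatter is random.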